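**Plan**
Retrosynthetic cuts: first the lactone bond O2–C3 of ring A (back to a 2-propynylbenzoic acid); then C5–C4a and C8–C8a of ring B (a silyloxy ketene-acetal diene plus methyl hexa-2,4-diynoate); then the CH2–CH2 bond next to the ring C benzyl carbon (benzyl bromide plus the enolate of 4,4-dimethoxybut-3-en-2-one); last ring C itself (a 4-methoxypyranone plus methyl methoxyacetate).
Forward order: ring C by pyranone recyclisation; the chain is joined by enolate alkylation and silylated to the diene; ring B by Diels–Alder benzannulation; ring A by saponification and 6-endo-dig lactonisation, the ring C phenol being freed in the saponification.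
Enabling feature: ring B carries 8-OMe and 6-OH in a 1,3 relation with the carboxyl carbon C1 on C8a, which is what a 1,1-dimethoxy-3-silyloxy diene and an ynoate deliver, and C4a bears the three-carbon arm C4–C3–CH3 that a propynyl group on the ynoate supplies.
Stereochemistry: the target has no stereocentre; the only geometric requirement is the Z silyl dienol ether, set in the enolisation of step 9.

Key step: step 12

Remark: ring A is the pyranone ring and ring B the benzo ring of the isocoumarin, ring C is the pendant arene; the single sp3 centre of the cycloadduct is racemic and is lost on aromatisation.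

**Route**

Step 1
Reactants: 1 4-methoxy-6-methyl-2H-pyran-2-one; 2 methyl methoxyacetate
Product: 4 4-methoxy-6-(3-methoxy-2-oxopropyl)-2H-pyran-2-one, via lithiated pyranone 3 (not isolated)
Conditions: LiN(i-Pr)2 (2.2 equiv), THF, −78 °C; then 2, −78 → −20 °C; aq. NH4Cl
Reagents that add atoms: none
Why: The 6-methyl group is a vinylogous ester alpha position, so the amide base gives the lithiated species 3, which undergoes Claisen-type acylation by the alpha-alkoxy ester, the second equivalent of base taking up the more acidic keto-pyranone product.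

Step 2
Reactants: 4 4-methoxy-6-(3-methoxy-2-oxopropyl)-2H-pyran-2-one
Product: 5 methyl 4-hydroxy-2-methoxy-6-(methoxymethyl)benzoate
Conditions: KOH, MeOH, rt; then 1 M HCl
Reagents that add atoms: methanol (CO)
Why: Methoxide opens the pyranone to a methyl 3-methoxy-5,7-dioxo-enoate whose ester alpha carbon adds to the terminal ketone in an intramolecular aldol condensation, and dehydration with enolisation gives the resorcylate with methoxy ortho and hydroxy para to the ester (pyranone-to-resorcylate recyclisation).

Step 3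
Reactants: 5 methyl 4-hydroxy-2-methoxy-6-(methoxymethyl)benzoate
Product: 6 methyl 4-[(tert-butyldimethylsilyl)oxy]-2-methoxy-6-(methoxymethyl)benzoate
Conditions: TBSCl, imidazole, DMF, rt
Reagents that add atoms: tert-butyldimethylsilyl chloride (CC(C)(C)[Si](C)(C)Cl)
Why: Standard silylation of an acidic phenol; the aryl silyl ether should survive hydride, enolate and thermal steps and is chosen because hydroxide removes it later together with the ester.

Step 4
Reactants: 6 methyl 4-[(tert-butyldimethylsilyl)oxy]-2-methoxy-6-(methoxymethyl)benzoate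
Product: 7 {4-[(tert-butyldimethylsilyl)oxy]-2-methoxy-6-(methoxymethyl)phenyl}methanol
Conditions: i-Bu2AlH (3 equiv), CH2Cl2, −78 → 0 °C; aq. potassium sodium tartrate
Reagents that add atoms: none
Why: Hydride reduction of the benzoate to the benzyl alcohol, with the aryl silyl ether and the benzylic methyl ether inert to the aluminium hydride.

Step 5
Reactants: 7 {4-[(tert-butyldimethylsilyl)oxy]-2-methoxy-6-(methoxymethyl)phenyl}methanol
Product: 8 [4-(bromomethyl)-3-methoxy-5-(methoxymethyl)phenoxy](tert-butyl)dimethylsilane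
Conditions: CBr4, PPh3, CH2Cl2, 0 °C; pentane trituration, filtration; used at once
Reagents that add atoms: tetrabromomethane (BrC(Br)(Br)Br)
Why: Appel reaction, in which bromide displaces the alkoxyphosphonium group under neutral conditions at low temperature, sparing the silyl ether and limiting ionisation of the electron-rich benzylic halide.

Step 6
Reactants: 9 acetyl chloride; 10 1,1-dichloroethene
Product: 12 4,4-dichlorobut-3-en-2-one, via 4,4,4-trichlorobutan-2-one 11 (not isolated)
Conditions: AlCl3, CH2Cl2, 0 °C → rt; ice/HCl work-up; distillation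
Reagents that add atoms: none
Why: Friedel–Crafts-type acylation of the alkene gives the beta-trichloromethyl ketone, which loses HCl by beta-elimination on distillation to give the conjugated dichlorovinyl ketone.

Step 7
Reactants: 12 4,4-dichlorobut-3-en-2-one
Product: 13 4,4-dimethoxybut-3-en-2-one
Conditions: NaOMe (2.1 equiv), MeOH, 0 °C → rt
Reagents that add atoms: sodium methoxide ([Na+].[O-]C)
Why: Two successive addition–elimination steps (vinylic substitution) at the beta carbon of the enone replace both chlorides by methoxide.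

Step 8
Reactants: 13 4,4-dimethoxybut-3-en-2-one; 8 [4-(bromomethyl)-3-methoxy-5-(methoxymethyl)phenoxy](tert-butyl)dimethylsilane
Product: 15 5-{4-[(tert-butyldimethylsilyl)oxy]-2-methoxy-6-(methoxymethyl)phenyl}-1,1-dimethoxypent-1-en-3-one, via lithium dienolate 14 (not isolated)
Conditions: LiN(i-Pr)2, THF, −78 °C (13 in slight excess); then 8, DMPU, −78 → −20 °C
Reagents that add atoms: none
Why: Kinetic deprotonation at the methyl group, the only enolisable site, gives the cross-conjugated lithium dienolate, which is C-alkylated by the reactive benzylic bromide in an SN2 reaction (alpha-prime alkylation of a vinylogous ester enolate).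

Step 9
Reactants: 15 5-{4-[(tert-butyldimethylsilyl)oxy]-2-methoxy-6-(methoxymethyl)phenyl}-1,1-dimethoxypent-1-en-3-one
Product: 17 {[(3Z)-5-{4-[(tert-butyldimethylsilyl)oxy]-2-methoxy-6-(methoxymethyl)phenyl}-1,1-dimethoxypenta-1,3-dien-3-yl]oxy}trimethylsilane, via lithium Z-dienolate 16 (not isolated)
Conditions: LiN(i-Pr)2, THF/DMPU, −78 °C; then Me3SiCl; pentane, filtration under argon; used crude
Reagents that add atoms: chlorotrimethylsilane (C[Si](C)(C)Cl)
Why: Kinetic enolisation at the only remaining alpha CH2 followed by O-silylation gives the silyl dienol ether, the polar cosolvent favouring the Z enolate so that the benzyl group lies trans to the ketene-acetal arm, as the s-cis diene requires.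

Step 10
Reactants: 18 1,4-bis(trimethylsilyl)buta-1,3-diyne
Product: 20 trimethyl(penta-1,3-diyn-1-yl)silane, via lithium silylbutadiynide 19 (not isolated)
Conditions: MeLi·LiBr (1.0 equiv), THF, 0 °C → rt; then MeI, rt
Reagents that add atoms: iodomethane (CI)
Why: Methyllithium attacks one silicon only, because the resulting acetylide resists a second cleavage, and the lithium butadiynide is then C-methylated by iodomethane (acetylide alkylation).

Step 11
Reactants: 20 trimethyl(penta-1,3-diyn-1-yl)silane
Product: 22 methyl hexa-2,4-diynoate, via pentadiynyllithium 21 (not isolated)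
Conditions: MeLi·LiBr, THF, 0 °C → rt; then added to ClCO2Me, −78 → 0 °C
Reagents that add atoms: methyl chloroformate (COC(=O)Cl)
Why: The same Si–C cleavage gives penta-1,3-diynyllithium, which is acylated by the chloroformate, inverse addition at low temperature stopping the reaction at the ester.

Step 12
Reactants: 17 {[(3Z)-5-{4-[(tert-butyldimethylsilyl)oxy]-2-methoxy-6-(methoxymethyl)phenyl}-1,1-dimethoxypenta-1,3-dien-3-yl]oxy}trimethylsilane; 22 methyl hexa-2,4-diynoate
Product: 25 methyl 3-({4-[(tert-butyldimethylsilyl)oxy]-2-methoxy-6-(methoxymethyl)phenyl}methyl)-4-hydroxy-6-methoxy-2-(prop-1-yn-1-yl)benzoate, via cyclohexa-1,4-diene cycloadduct 23 (not isolated), via aryl trimethylsilyl ether 24 (not isolated)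
Conditions: 22 (1.5 equiv), PhMe, 90 °C, sealed; then 0.5 M HCl, THF, 0 °C → rt
Reagents that add atoms: none
Why: The electron-rich diene 17 and the electron-poor ynoate 22 should combine in a concerted but strongly asynchronous normal-demand Diels–Alder reaction, the silyl enol ether terminus that carries the ring C benzyl group (future C5) bonding to the beta carbon of the ynoate (future C4a) and the ketene-acetal carbon (future C8) closing onto the alpha carbon (future C8a). The closest known reaction type is the benzannulation of 1,1-dialkoxy-3-silyloxybuta-1,3-dienes with acetylenic esters to 4-hydroxy-2-alkoxybenzoates. Ring B closes by intermolecular (4+2) cycloaddition, both ring bonds arising in one event; cycloadduct 23 then aromatises by 1,4-elimination of methanol to 24, whose trimethylsilyl ether is cleaved by dilute acid while the bulkier tert-butyldimethylsilyl ether stays. The only new sp3 centre, in 23, is racemic and vanishes on aromatisation, so no stereocontrol is needed. Regiochemistry follows from pairing the most nucleophilic diene terminus with the ynoate beta carbon, and the Z geometry of 17 keeps the benzyl substituent on the outside of the s-cis diene. Reaction at the ester-bearing triple bond is expected because only that alkyne has the ester on one terminus and a slim, electron-withdrawing alkynyl group on the other, whereas the distal alkyne is capped by a donating methyl group.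

Step 13
Reactants: 25 methyl 3-({4-[(tert-butyldimethylsilyl)oxy]-2-methoxy-6-(methoxymethyl)phenyl}methyl)-4-hydroxy-6-methoxy-2-(prop-1-yn-1-yl)benzoate
Product: 27 4-hydroxy-3-{[4-hydroxy-2-methoxy-6-(methoxymethyl)phenyl]methyl}-6-methoxy-2-(prop-1-yn-1-yl)benzoic acid, via desilylated diphenol ester 26 (not isolated)
Conditions: KOH (excess), MeOH/H2O, 65 °C; then 1 M HCl to pH 3, 0 °C
Reagents that add atoms: potassium hydroxide ([K+].[OH-])
Why: Hydroxide first cleaves the aryl silyl ether (attack at silicon, phenoxide leaving group) and then saponifies the hindered benzoate by acyl substitution, the protic medium keeping the carboxylate from adding to the alkyne.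

Step 14
Reactants: 27 4-hydroxy-3-{[4-hydroxy-2-methoxy-6-(methoxymethyl)phenyl]methyl}-6-methoxy-2-(prop-1-yn-1-yl)benzoic acid
Product: 28 6-hydroxy-5-{[4-hydroxy-2-methoxy-6-(methoxymethyl)phenyl]methyl}-8-methoxy-3-methyl-1H-isochromen-1-one (target)
Conditions: AgOTf (10 mol%), CH2Cl2, rt, dark
Reagents that add atoms: none
Why: Cationic silver activates the alkyne as a pi-acid and the carboxyl oxygen attacks the methyl-bearing alkyne carbon anti to the metal in a 6-endo-dig cycloisomerisation, protodemetalation giving the 3-methylisocoumarin while both phenols, which cannot reach the alkyne, stay untouched.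

**Compound list**
1 | 4-methoxy-6-methyl-2H-pyran-2-one | COc1cc(C)oc(=O)c1 | starting material
2 | methyl methoxyacetate | COCC(=O)OC | starting material
3 | (4-methoxy-2-oxo-2H-pyran-6-yl)methyllithium | [Li]Cc1cc(OC)cc(=O)o1 | intermediate
4 | 4-methoxy-6-(3-methoxy-2-oxopropyl)-2H-pyran-2-one | COCC(=O)Cc1cc(OC)cc(=O)o1 | intermediate
5 | methyl 4-hydroxy-2-methoxy-6-(methoxymethyl)benzoate | COCc1cc(O)cc(OC)c1C(=O)OC | intermediate
6 | methyl 4-[(tert-butyldimethylsilyl)oxy]-2-methoxy-6-(methoxymethyl)benzoate | COCc1cc(O[Si](C)(C)C(C)(C)C)cc(OC)c1C(=O)OC | intermediate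
7 | {4-[(tert-butyldimethylsilyl)oxy]-2-methoxy-6-(methoxymethyl)phenyl}methanol | COCc1cc(O[Si](C)(C)C(C)(C)C)cc(OC)c1CO | intermediate
8 | [4-(bromomethyl)-3-methoxy-5-(methoxymethyl)phenoxy](tert-butyl)dimethylsilane | COCc1cc(O[Si](C)(C)C(C)(C)C)cc(OC)c1CBr | intermediate
9 | acetyl chloride | CC(=O)Cl | starting material
10 | 1,1-dichloroethene | C=C(Cl)Cl | starting material
11 | 4,4,4-trichlorobutan-2-one | CC(=O)CC(Cl)(Cl)Cl | intermediate
12 | 4,4-dichlorobut-3-en-2-one | CC(=O)C=C(Cl)Cl | intermediate
13 | 4,4-dimethoxybut-3-en-2-one | COC(OC)=CC(C)=O | intermediate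
14 | lithium 4,4-dimethoxybuta-1,3-dien-2-olate | COC(OC)=CC(=C)O[Li] | intermediate
15 | 5-{4-[(tert-butyldimethylsilyl)oxy]-2-methoxy-6-(methoxymethyl)phenyl}-1,1-dimethoxypent-1-en-3-one | COC(OC)=CC(=O)CCc1c(COC)cc(O[Si](C)(C)C(C)(C)C)cc1OC | intermediate
16 | lithium (3Z)-5-{4-[(tert-butyldimethylsilyl)oxy]-2-methoxy-6-(methoxymethyl)phenyl}-1,1-dimethoxypenta-1,3-dien-3-olate | COC(OC)=C/C(=C/Cc1c(COC)cc(O[Si](C)(C)C(C)(C)C)cc1OC)O[Li] | intermediate
17 | {[(3Z)-5-{4-[(tert-butyldimethylsilyl)oxy]-2-methoxy-6-(methoxymethyl)phenyl}-1,1-dimethoxypenta-1,3-dien-3-yl]oxy}trimethylsilane | COC(OC)=C/C(=C/Cc1c(COC)cc(O[Si](C)(C)C(C)(C)C)cc1OC)O[Si](C)(C)C | intermediate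
18 | 1,4-bis(trimethylsilyl)buta-1,3-diyne | C[Si](C)(C)C#CC#C[Si](C)(C)C | starting material
19 | [4-(trimethylsilyl)buta-1,3-diyn-1-yl]lithium | [Li]C#CC#C[Si](C)(C)C | intermediate
20 | trimethyl(penta-1,3-diyn-1-yl)silane | CC#CC#C[Si](C)(C)C | intermediate
21 | penta-1,3-diyn-1-yllithium | [Li]C#CC#CC | intermediate
22 | methyl hexa-2,4-diynoate | CC#CC#CC(=O)OC | intermediate
23 | methyl 3-({4-[(tert-butyldimethylsilyl)oxy]-2-methoxy-6-(methoxymethyl)phenyl}methyl)-6,6-dimethoxy-2-(prop-1-yn-1-yl)-4-[(trimethylsilyl)oxy]cyclohexa-1,4-diene-1-carboxylate (racemic) | COC(=O)C1=C(C#CC)C(Cc2c(COC)cc(O[Si](C)(C)C(C)(C)C)cc2OC)C(O[Si](C)(C)C)=CC1(OC)OC | intermediate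
24 | methyl 3-({4-[(tert-butyldimethylsilyl)oxy]-2-methoxy-6-(methoxymethyl)phenyl}methyl)-6-methoxy-2-(prop-1-yn-1-yl)-4-[(trimethylsilyl)oxy]benzoate | COC(=O)c1c(OC)cc(O[Si](C)(C)C)c(Cc2c(COC)cc(O[Si](C)(C)C(C)(C)C)cc2OC)c1C#CC | intermediate
25 | methyl 3-({4-[(tert-butyldimethylsilyl)oxy]-2-methoxy-6-(methoxymethyl)phenyl}methyl)-4-hydroxy-6-methoxy-2-(prop-1-yn-1-yl)benzoate | COC(=O)c1c(OC)cc(O)c(Cc2c(COC)cc(O[Si](C)(C)C(C)(C)C)cc2OC)c1C#CC | intermediate
26 | methyl 4-hydroxy-3-{[4-hydroxy-2-methoxy-6-(methoxymethyl)phenyl]methyl}-6-methoxy-2-(prop-1-yn-1-yl)benzoate | COC(=O)c1c(OC)cc(O)c(Cc2c(COC)cc(O)cc2OC)c1C#CC | intermediate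
27 | 4-hydroxy-3-{[4-hydroxy-2-methoxy-6-(methoxymethyl)phenyl]methyl}-6-methoxy-2-(prop-1-yn-1-yl)benzoic acid | OC(=O)c1c(OC)cc(O)c(Cc2c(COC)cc(O)cc2OC)c1C#CC | intermediate
28 | 6-hydroxy-5-{[4-hydroxy-2-methoxy-6-(methoxymethyl)phenyl]methyl}-8-methoxy-3-methyl-1H-isochromen-1-one | COCc1cc(O)cc(OC)c1Cc1c(O)cc(OC)c2c(=O)oc(C)cc12 | target

**Count**
Total step count: 14.
Longest linear sequence: 10 steps (steps 1–5, 8, 9, 12, 13, 14).

**Steps most likely to fail**

Step 12. The cycloaddition may take place across the distal, methyl-capped triple bond, or stop at conjugate addition without ring closure. Bond formation between two substituted termini may also be slow enough for the diynoate to decompose thermally. The fallback sets out from diene 17 and comes back at phenol 25. The dienophile is changed to methyl 3-bromopropiolate F1 (from methyl propiolate, N-bromosuccinimide and catalytic AgNO3 in acetone), which has a single triple bond and forms the same two ring bonds. The bromo cycloadduct F2 should lose methanol to the aryl trimethylsilyl ether F3, and dilute acid then gives methyl 2-bromo-3-({4-[(tert-butyldimethylsilyl)oxy]-2-methoxy-6-(methoxymethyl)phenyl}methyl)-4-hydroxy-6-methoxybenzoate F4. A copper-free Sonogashira coupling of F4 with propyne (PdCl2(MeCN)2, XPhos, Cs2CO3, MeCN) installs the propynyl group after the ring is built and delivers 25.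

Step 8. The electron-rich benzylic bromide may ionise before or during the alkylation, with participation of the ortho methoxymethyl oxygen or self-condensation, and proton transfer between product and enolate may cause over-alkylation. The fallback sets out from alcohol 7 and enone 13 and comes back at ketone 15. Oxidation of 7 with MnO2 gives 4-[(tert-butyldimethylsilyl)oxy]-2-methoxy-6-(methoxymethyl)benzaldehyde F5. Aldol addition of lithium dienolate 14 gives the racemic beta-hydroxy ketone F6, and dehydration (MsCl, Et3N) gives the (E)-dienone F7. Conjugate reduction of the styrenic enone with [(Ph3P)CuH]6 then gives 15; the beta,beta-dimethoxy enone is too electron-rich and hindered to accept hydride. No benzylic halide is handled on this path.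

Step 14. The carboxyl group may attack the ring-proximal alkyne carbon in a 5-exo-dig closure, giving the alkylidene phthalide alongside or instead of 6-endo closure. The fallback sets out from ester 25 and comes back at target 28, and it closes ring A on the ester without a free acid. Silylation of the 6-hydroxy group (TBSCl, imidazole) gives the bis-silyl ether F8. Iodocyclisation with I2 in CH2Cl2, in which the ester carbonyl oxygen attacks the iodonium-activated alkyne at the methyl-bearing carbon and iodide removes the O-methyl group, gives the 4-iodoisocoumarin F9. Reductive deiodination (Pd(OAc)2, PPh3, HCO2Na, DMF) gives the bis-silyl isocoumarin F10, and Bu4NF/AcOH in THF releases both phenols to give 28.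

**Further compounds**
F1 | step 12 | methyl 3-bromopropiolate | COC(=O)C#CBr
F2 | step 12 | methyl 2-bromo-3-({4-[(tert-butyldimethylsilyl)oxy]-2-methoxy-6-(methoxymethyl)phenyl}methyl)-6,6-dimethoxy-4-[(trimethylsilyl)oxy]cyclohexa-1,4-diene-1-carboxylate (racemic) | COC(=O)C1=C(Br)C(Cc2c(COC)cc(O[Si](C)(C)C(C)(C)C)cc2OC)C(O[Si](C)(C)C)=CC1(OC)OC
F3 | step 12 | methyl 2-bromo-3-({4-[(tert-butyldimethylsilyl)oxy]-2-methoxy-6-(methoxymethyl)phenyl}methyl)-6-methoxy-4-[(trimethylsilyl)oxy]benzoate | COC(=O)c1c(OC)cc(O[Si](C)(C)C)c(Cc2c(COC)cc(O[Si](C)(C)C(C)(C)C)cc2OC)c1Br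
F4 | step 12 | methyl 2-bromo-3-({4-[(tert-butyldimethylsilyl)oxy]-2-methoxy-6-(methoxymethyl)phenyl}methyl)-4-hydroxy-6-methoxybenzoate | COC(=O)c1c(OC)cc(O)c(Cc2c(COC)cc(O[Si](C)(C)C(C)(C)C)cc2OC)c1Br
F5 | step 8 | 4-[(tert-butyldimethylsilyl)oxy]-2-methoxy-6-(methoxymethyl)benzaldehyde | COCc1cc(O[Si](C)(C)C(C)(C)C)cc(OC)c1C=O
F6 | step 8 | 5-{4-[(tert-butyldimethylsilyl)oxy]-2-methoxy-6-(methoxymethyl)phenyl}-5-hydroxy-1,1-dimethoxypent-1-en-3-one (racemic) | COC(OC)=CC(=O)CC(O)c1c(COC)cc(O[Si](C)(C)C(C)(C)C)cc1OC
F7 | step 8 | (4E)-5-{4-[(tert-butyldimethylsilyl)oxy]-2-methoxy-6-(methoxymethyl)phenyl}-1,1-dimethoxypenta-1,4-dien-3-one | COC(OC)=CC(=O)/C=C/c1c(COC)cc(O[Si](C)(C)C(C)(C)C)cc1OC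
F8 | step 14 | methyl 4-[(tert-butyldimethylsilyl)oxy]-3-({4-[(tert-butyldimethylsilyl)oxy]-2-methoxy-6-(methoxymethyl)phenyl}methyl)-6-methoxy-2-(prop-1-yn-1-yl)benzoate | COC(=O)c1c(OC)cc(O[Si](C)(C)C(C)(C)C)c(Cc2c(COC)cc(O[Si](C)(C)C(C)(C)C)cc2OC)c1C#CC
F9 | step 14 | 6-[(tert-butyldimethylsilyl)oxy]-5-({4-[(tert-butyldimethylsilyl)oxy]-2-methoxy-6-(methoxymethyl)phenyl}methyl)-4-iodo-8-methoxy-3-methyl-1H-isochromen-1-one | COCc1cc(O[Si](C)(C)C(C)(C)C)cc(OC)c1Cc1c(O[Si](C)(C)C(C)(C)C)cc(OC)c2c(=O)oc(C)c(I)c12
F10 | step 14 | 6-[(tert-butyldimethylsilyl)oxy]-5-({4-[(tert-butyldimethylsilyl)oxy]-2-methoxy-6-(methoxymethyl)phenyl}methyl)-8-methoxy-3-methyl-1H-isochromen-1-one | COCc1cc(O[Si](C)(C)C(C)(C)C)cc(OC)c1Cc1c(O[Si](C)(C)C(C)(C)C)cc(OC)c2c(=O)oc(C)cc12
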